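**Retrosynthetic overview**
- The target is a symmetric tetramer: filicinic acid ring – CH2 – phloroglucinol ring – CH2 – phloroglucinol ring – CH2 – filicinic acid ring. Cut the two outer CH2 bridges first: central bis(butyrylphloroglucinol)methane + 2 × butyrylfilicinic acid, each joined through one CH2 (Mannich base, then enone Michael addition).
- Central diarylmethane ⇒ both benzene rings made together from a methylene-bridged bis(4-hydroxy-2-pyranone) by twofold lactone methanolysis and Claisen recyclisation (key step). The pyranone C3 bridge fixes the single-bridge regiochemistry and leaves one free C–H per ring.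
- Bis-pyranone ⇒ 2 × 4-hydroxy-6-(2-oxopentyl)-2-pyranone + formaldehyde; that pyranone ⇒ triacetic acid lactone dianion + butanoyl Weinreb amide.
- Butyrylfilicinic acid ⇒ dearomatising gem-dimethylation of commercial 2,4,6-trihydroxybutyrophenone.
- Ring order: the two central benzene rings form together (step 3); the two outer cyclohexadienone rings come from a bought benzene ring (step 4) and are attached last (step 5).

Assumption: the target has no stereocentre (each quaternary carbon carries two methyl groups) and is achiral, so the structure drawn is the only stereoisomer; all compounds are written in one enol tautomer.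

**Step 1**
Reactants: 1 4-hydroxy-6-methyl-2H-pyran-2-one (triacetic acid lactone); 2 N-methoxy-N-methylbutanamide
Product: 3 4-hydroxy-6-(2-oxopentyl)-2H-pyran-2-one
Conditions: LiN(iPr)2 (2.5 equiv), THF, −78 °C, 1 h; then 2 (1.1 equiv), −78 → 0 °C; 1 M HCl
Reagents that add atoms: none
Why: Two equivalents of base give the O,C-dianion of 1 (4-OLi and 6-CH2Li), which is acylated only at the exocyclic carbon by the Weinreb amide, whose stable tetrahedral chelate prevents over-addition and proton quenching by the product (Harris-type dianion γ-acylation, a Claisen-type C-acylation); no stereocentre is formed.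

**Step 2**
Reactants: 3 4-hydroxy-6-(2-oxopentyl)-2H-pyran-2-one (two molecules)
Product: 5 3,3'-methylenebis[4-hydroxy-6-(2-oxopentyl)-2H-pyran-2-one], via methylidene pyrandione 4 (not isolated)
Conditions: 37% aq. HCHO (0.52 equiv), EtOH, 60 °C, 3 h, no base; filter the precipitate
Reagents that add atoms: formaldehyde, C=O
Why: C3 of the 4-hydroxypyranone (a vinylogous acid, pKa about 5) is by far the most nucleophilic carbon without added base, so Knoevenagel condensation with formaldehyde gives 4 and a second molecule of 3 adds at once in a Michael reaction (dicoumarol-type methylene bridging), while the less acidic side-chain CH2 stays untouched; no stereocentre is formed.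

**Step 3 (key step)**
Reactants: 5 3,3'-methylenebis[4-hydroxy-6-(2-oxopentyl)-2H-pyran-2-one]
Product: 9 bis(3-butanoyl-2,4,6-trihydroxyphenyl)methane, via ring-opened triketo ester 6 (not isolated), via mono-aryl pyranone 7 (not isolated), via aryl triketo ester 8 (not isolated)
Conditions: Mg(OMe)2 (10 equiv), MeOH, reflux, 18 h, argon; then 2 M HCl, 0 °C
Reagents that add atoms: none
Why: Proposed new method: methoxide opens one pyranone lactone to the methyl 3,5,7-triketo ester 6, whose C6 carbanion (between two ketones) closes onto the ester in a Dieckmann-type Claisen condensation made irreversible by aromatisation to the phloroglucinolate 7, and the same opening (to 8) and closure repeat on the second pyranone so that two benzene rings form in one operation; the C3 substituent shuts off the competing aldol (resorcylate) mode because that closure would need a quaternary ring carbon that cannot aromatise, and each opened arm should cyclise faster than the second anionic lactone opens, which keeps the two arms from condensing with each other; the closest known reaction type is the biomimetic recyclisation of single 4-hydroxy-6-(2-oxoalkyl)-2-pyranones to acylphloroglucinols with Mg(OMe)2 in MeOH; no stereocentre is formed.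

**Step 4**
Reactants: 10 1-(2,4,6-trihydroxyphenyl)butan-1-one
Product: 11 2-butanoyl-3,5-dihydroxy-4,4-dimethylcyclohexa-2,5-dien-1-one (butyrylfilicinic acid)
Conditions: NaOMe (3.2 equiv), MeI (2.4 equiv), MeOH, 0 °C → rt, 16 h; 1 M HCl; chromatography
Reagents that add atoms: iodomethane, CI
Why: The phloroglucinolate is C-methylated twice at the same ring carbon between two oxygens, the second alkylation dearomatising the ring to the β-triketone enol (phenolate C-alkylation, the standard preparation of acylfilicinic acids); the new quaternary carbon carries two identical methyl groups, so no stereocentre arises.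

**Step 5**
Reactants: 9 bis(3-butanoyl-2,4,6-trihydroxyphenyl)methane (1 equiv); 11 2-butanoyl-3,5-dihydroxy-4,4-dimethylcyclohexa-2,5-dien-1-one (2.2 equiv)
Product: 14 bis{3-butanoyl-5-[(5-butanoyl-2,4-dihydroxy-3,3-dimethyl-6-oxocyclohexa-1,4-dien-1-yl)methyl]-2,4,6-trihydroxyphenyl}methane (target CNP0110234.0), via Mannich base 12 (not isolated), via exocyclic enone 13 (not isolated)
Conditions: 11, [Me2N=CH2]I (2.2 equiv), MeCN, 0 °C → rt, 1 h; then 9, NaOAc (2.5 equiv), AcOH (10 vol %), 50 °C, 8 h
Reagents that add atoms: N,N-dimethylmethyleneiminium iodide (Eschenmoser's salt), C=[N+](C)C.[I-]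
Why: The only free ring carbon of 11 is aminomethylated (Mannich reaction) to 12, which on buffered warming loses dimethylamine to the enone 13 (a vinylogous ortho-quinone methide), and the single free ring C–H of each phloroglucinol ring of 9 adds to it in a Friedel–Crafts-type Michael addition; each partner has only one open position, so no oligomers can grow, and no stereocentre is formed.

**Compound list**
1 | 4-hydroxy-6-methyl-2H-pyran-2-one (triacetic acid lactone) | CC1=CC(O)=CC(=O)O1 | starting material
2 | N-methoxy-N-methylbutanamide | CCCC(=O)N(C)OC | starting material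
3 | 4-hydroxy-6-(2-oxopentyl)-2H-pyran-2-one | CCCC(=O)CC1=CC(O)=CC(=O)O1 | intermediate
4 | 3-methylidene-6-(2-oxopentyl)-2H-pyran-2,4(3H)-dione | CCCC(=O)CC1=CC(=O)C(=C)C(=O)O1 | intermediate (not isolated)
5 | 3,3'-methylenebis[4-hydroxy-6-(2-oxopentyl)-2H-pyran-2-one] | CCCC(=O)CC1=CC(O)=C(CC2=C(O)C=C(CC(=O)CCC)OC2=O)C(=O)O1 | intermediate
6 | methyl 2-{[4-hydroxy-2-oxo-6-(2-oxopentyl)-2H-pyran-3-yl]methyl}-3,5,7-trioxodecanoate (C2 configurationally labile, no defined configuration) | CCCC(=O)CC(=O)CC(=O)C(CC1=C(O)C=C(CC(=O)CCC)OC1=O)C(=O)OC | intermediate (not isolated)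
7 | 3-[(3-butanoyl-2,4,6-trihydroxyphenyl)methyl]-4-hydroxy-6-(2-oxopentyl)-2H-pyran-2-one | CCCC(=O)CC1=CC(O)=C(Cc2c(O)cc(O)c(C(=O)CCC)c2O)C(=O)O1 | intermediate (not isolated)
8 | methyl 2-[(3-butanoyl-2,4,6-trihydroxyphenyl)methyl]-3,5,7-trioxodecanoate (C2 configurationally labile, no defined configuration) | CCCC(=O)CC(=O)CC(=O)C(Cc1c(O)cc(O)c(C(=O)CCC)c1O)C(=O)OC | intermediate (not isolated)
9 | bis(3-butanoyl-2,4,6-trihydroxyphenyl)methane | CCCC(=O)c1c(O)cc(O)c(Cc2c(O)cc(O)c(C(=O)CCC)c2O)c1O | intermediate
10 | 1-(2,4,6-trihydroxyphenyl)butan-1-one | CCCC(=O)c1c(O)cc(O)cc1O | starting material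
11 | 2-butanoyl-3,5-dihydroxy-4,4-dimethylcyclohexa-2,5-dien-1-one (butyrylfilicinic acid) | CCCC(=O)C1=C(O)C(C)(C)C(O)=CC1=O | intermediate
12 | 2-butanoyl-6-[(dimethylamino)methyl]-3,5-dihydroxy-4,4-dimethylcyclohexa-2,5-dien-1-one | CCCC(=O)C1=C(O)C(C)(C)C(O)=C(CN(C)C)C1=O | intermediate (not isolated)
13 | 2-butanoyl-3-hydroxy-4,4-dimethyl-6-methylidenecyclohex-2-ene-1,5-dione | CCCC(=O)C1=C(O)C(C)(C)C(=O)C(=C)C1=O | intermediate (not isolated)
14 | bis{3-butanoyl-5-[(5-butanoyl-2,4-dihydroxy-3,3-dimethyl-6-oxocyclohexa-1,4-dien-1-yl)methyl]-2,4,6-trihydroxyphenyl}methane | CCCC(=O)C1=C(O)C(C)(C)C(O)=C(Cc2c(O)c(Cc3c(O)c(CC4=C(O)C(C)(C)C(O)=C(C(=O)CCC)C4=O)c(O)c(C(=O)CCC)c3O)c(O)c(C(=O)CCC)c2O)C1=O | target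

**Totals**
Total step count: 5. Longest linear sequence: 4 steps (steps 1, 2, 3, 5); step 4 is a one-step branch.

**Steps most likely to fail**

Step 3 is the riskiest. The two arms sit 1,5 to each other across the CH2 bridge, so once opened they could condense with each other (Hagemann-type aldol or cross-arm Dieckmann closure). The bridge could also fragment by retro-Michael reaction in hot methoxide, or the second ring could fail to close. The fallback sets out from 5 and comes back at 9. Mitsunobu O-methylation of both acidic 4-OH groups (MeOH, PPh3, diisopropyl azodicarboxylate, THF, 0 °C → rt) gives 3,3'-methylenebis[4-methoxy-6-(2-oxopentyl)-2H-pyran-2-one] F1. As enol ethers the two units can no longer fragment by retro-Michael reaction, C3 and C4 of each arm no longer act as β-diketone donor or acceptor toward the other arm, and the neutral lactones are more electrophilic. The same twofold recyclisation (Mg(OMe)2, MeOH, reflux) then gives bis(3-butanoyl-2,4-dihydroxy-6-methoxyphenyl)methane F2, still with both rings formed in one operation. BBr3 (CH2Cl2, −78 → 0 °C) cleaves both aryl methyl ethers to return to 9.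

Step 5 is the second risk. Unconsumed 11 can capture 13 to give the symmetrical filicinic acid dimer, 13 can dimerise by hetero-Diels–Alder reaction, and methylene bridges of this class can exchange under basic conditions. The fallback reverses the roles of the partners; it sets out from 9 and comes back at 14. Twofold aminomethylation of 9 with [Me2N=CH2]I (MeCN, rt) gives bis{3-butanoyl-5-[(dimethylamino)methyl]-2,4,6-trihydroxyphenyl}methane F3, in which every ring position of the central unit is blocked. Heating F3 with an excess of 11 (4 equiv, dioxane, 90 °C) expels dimethylamine to form an ortho-quinone methide at each ring, which is trapped at C6 of 11, the only nucleophile with a free position, to give 14. The excess 11 is recovered.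

Step 2 is the third risk. Formaldehyde may also attack the side-chain CH2 of 3 and give mixed or oligomeric bridged products. The fallback installs the bridge before the side chains; it sets out from 1 and comes back at 5. Compound 1 and aqueous formaldehyde (EtOH, 60 °C) give 3,3'-methylenebis(4-hydroxy-6-methyl-2H-pyran-2-one) F4, which has no competing methylene. Its tetra-anion (LiN(iPr)2, 5 equiv, THF with N,N'-dimethylpropyleneurea, −78 °C) is acylated at both 6-methyl groups with 2 (2.2 equiv) to give 5.

**Further compounds**
F1 | step 3 | 3,3'-methylenebis[4-methoxy-6-(2-oxopentyl)-2H-pyran-2-one] | CCCC(=O)CC1=CC(OC)=C(CC2=C(OC)C=C(CC(=O)CCC)OC2=O)C(=O)O1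
F2 | step 3 | bis(3-butanoyl-2,4-dihydroxy-6-methoxyphenyl)methane | CCCC(=O)c1c(O)cc(OC)c(Cc2c(OC)cc(O)c(C(=O)CCC)c2O)c1O
F3 | step 5 | bis{3-butanoyl-5-[(dimethylamino)methyl]-2,4,6-trihydroxyphenyl}methane | CCCC(=O)c1c(O)c(CN(C)C)c(O)c(Cc2c(O)c(CN(C)C)c(O)c(C(=O)CCC)c2O)c1O
F4 | step 2 | 3,3'-methylenebis(4-hydroxy-6-methyl-2H-pyran-2-one) | CC1=CC(O)=C(CC2=C(O)C=C(C)OC2=O)C(=O)O1
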